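**Retrosynthetic overview**
1. Target indenone ⇒ a tris-azulene "hub" azulenol by oxidative 7→6 ring contraction (one hub carbon lost as formate). The indenone benzene ring is the only ring built, and it is built last.
2. Tertiary alcohol ⇒ hydration of the azulenoquinone methide obtained by dehydrogenating the 7-isopropyl hub azulenol.
3. The two azulenyl–hub bonds ⇒ twofold dehydrogenative arylation of guaiazulen-3-ol at its ortho/para-type positions C2 and C5 by two guaiazulenes.
4. Guaiazulen-3-ol ⇒ guaiazulene by C3 benzoyloxylation.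
5. Ring order: all three azulene bicycles are bought as guaiazulene; the indenone five-membered ring is inherited from the hub; the six-membered ring is formed in the final step.

Assumption: the SMILES has no stereodescriptor and the molecule has no stereogenic centre, so the achiral compound as drawn is made; rotation about the two azulenyl–indenone bonds is left uncontrolled.

Notation: Gu = guaiazulen-3-yl = 3,8-dimethyl-5-(propan-2-yl)azulen-1-yl. The central (hub) unit keeps guaiazulene numbering (C1-Me, C4-Me, C7-iPr, oxygen on C3). Hub C3, C2, C1, C8a, C7, C6, C5, C4, C3a become indenone C1, C2, C3, C3a, C4, C5, C6, C7, C7a; hub C8 is excised.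

Step 1
Reactants: 1 guaiazulene (1,4-dimethyl-7-isopropylazulene)
Product: 2 7-isopropyl-1,4-dimethylazulen-3-yl benzoate
Conditions: (BzO)2 (1.0 equiv), CH2Cl2, 0 °C → rt, dark, Ar
Reagents that add atoms: dibenzoyl peroxide, O=C(OOC(=O)c1ccccc1)c1ccccc1
Why: Electrophilic C–H acyloxylation: C3, the only free and most nucleophilic five-ring carbon of guaiazulene, attacks the O–O bond of the peroxide (SN2 at oxygen, the benzoyloxylation known for azulene and indoles with diacyl peroxides) and the azulenium ion loses a proton to benzoate; no stereocentre is formed.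

Step 2
Reactants: 2 7-isopropyl-1,4-dimethylazulen-3-yl benzoate; 1 guaiazulene (two molecules incorporated)
Product: 5 2,5-di(Gu)-7-isopropyl-1,4-dimethylazulen-3-ol, via guaiazulen-3-ol 3 (not isolated), via mono-azulenyl azulenol 4 (not isolated)
Conditions: NaOMe (1.05 equiv), MeOH/THF, 0 °C, Ar, evaporate; 1 (4 equiv), PhI(OAc)2 (2.1 equiv, slow addition), HFIP/CH2Cl2 1:4, −40 → 0 °C; work-up and short deactivated-silica column under Ar, product stored cold under Ar and used promptly
Reagents that add atoms: none
Why: Proposed new method: methanolysis frees azulenol 3, by far the most easily oxidised species present, which PhI(OAc)2 in HFIP converts by two-electron oxidation into a phenoxenium-type 3-oxoazulenium ion with positive charge at C2, C3a, C5, C7 and C8a; guaiazulene, a strong carbon nucleophile at its own C3, adds at the two charge-bearing C–H sites (giving 4, then after a second oxidation 5) and proton loss rearomatises the hub, the closest known reaction type being the trivalent-iodine dehydrogenative phenol–arene cross-coupling (Kita type), and the product azulenol, shielded at its oxygen by the C2 azulenyl group, is handled strictly under Ar because it is the substrate that step 3 oxidises on purpose; no stereocentre is formed.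

Step 3
Reactants: 5 2,5-di(Gu)-7-isopropyl-1,4-dimethylazulen-3-ol
Product: 11 4-(2-hydroxypropan-2-yl)-3,7-dimethyl-2,6-di(Gu)-1H-inden-1-one (target CNP0151235.0), via quinone methide 6 (not isolated), via carbinol azulenol 7 (not isolated), via C7 hydroperoxide 8 (not isolated), via seco keto-aldehyde 9 (not isolated), via formyl carbinol 10 (not isolated)
Conditions: Ag2O (1.05 equiv), AcOH (1 equiv), THF/H2O 4:1 (degassed), 0 °C, Ar; then K2CO3 (4 equiv), O2 (1 atm), 0 °C → rt
Reagents that add atoms: water, O
Why: Proposed new method: Ag2O dehydrogenates azulenol 5 (azulenoxyl radical disproportionation, the classical p-alkylphenol → quinone methide reaction) to the extended quinone methide 6, whose acid-catalysed 1,8-hydration rearomatises the hub and gives carbinol 7 (only the hub carries the hydroxyl, so the other two isopropyl groups are untouched); the azulenolate of 7 is then oxygenated by O2 at the para-type carbon C7 (or at C8a, which converges) to peroxide 8, whose peroxide anion adds to the adjacent dienone δ-carbon C8 and cleaves as a dioxetane (Hock-type C–C scission) to seco keto-aldehyde 9, the vinylogous enolate of 9 closes C8a→C7 by aldol addition to the six-membered ring of 10, and retro-Claisen loss of the formyl carbon (hub C8) as formate with β-elimination of the C7 hydroxyl aromatises the new ring to 11; the closest known reaction types are phenolate/enolate autoxidation to hydroperoxides, dioxetane or Hock cleavage, intramolecular aldol addition and deformylative aromatisation, and the sp3 centres of 8 and 10 are racemic, transient and erased on aromatisation.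

**Compound list**
1 | guaiazulene (1,4-dimethyl-7-isopropylazulene) | Cc1ccc2c(C)ccc(C(C)C)cc1-2 | starting material
2 | 7-isopropyl-1,4-dimethylazulen-3-yl benzoate | O=C(Oc1cc(C)c2cc(C(C)C)ccc(C)c1-2)c1ccccc1 | intermediate
3 | 7-isopropyl-1,4-dimethylazulen-3-ol (guaiazulen-3-ol) | Oc1cc(C)c2cc(C(C)C)ccc(C)c1-2 | intermediate
4 | 2-(Gu)-7-isopropyl-1,4-dimethylazulen-3-ol (C2-first order assumed; the order of the two arylations does not matter) | Oc1c(-c3cc(C)c4cc(C(C)C)ccc(C)c3-4)c(C)c2cc(C(C)C)ccc(C)c1-2 | intermediate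
5 | 2,5-di(Gu)-7-isopropyl-1,4-dimethylazulen-3-ol | Oc1c(-c3cc(C)c4cc(C(C)C)ccc(C)c3-4)c(C)c2cc(C(C)C)cc(-c3cc(C)c4cc(C(C)C)ccc(C)c3-4)c(C)c1-2 | intermediate
6 | 2,5-di(Gu)-1,4-dimethyl-7-(propan-2-ylidene)azulen-3(7H)-one (quinone methide) | O=C1C(-c3cc(C)c4cc(C(C)C)ccc(C)c3-4)=C(C)C2=CC(=C(C)C)C=C(-c3cc(C)c4cc(C(C)C)ccc(C)c3-4)C(C)=C12 | intermediate
7 | 2,5-di(Gu)-7-(2-hydroxypropan-2-yl)-1,4-dimethylazulen-3-ol | Oc1c(-c3cc(C)c4cc(C(C)C)ccc(C)c3-4)c(C)c2cc(C(C)(C)O)cc(-c3cc(C)c4cc(C(C)C)ccc(C)c3-4)c(C)c1-2 | intermediate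
8 | 2,5-di(Gu)-7-hydroperoxy-7-(2-hydroxypropan-2-yl)-1,4-dimethylazulen-3(7H)-one (racemic at C7) | O=C1C(-c3cc(C)c4cc(C(C)C)ccc(C)c3-4)=C(C)C2=CC(OO)(C(C)(C)O)C=C(-c3cc(C)c4cc(C(C)C)ccc(C)c3-4)C(C)=C12 | intermediate
9 | 7,8-seco keto-aldehyde (hub C7–C8 bond cleaved; C8 is a formyl group on C8a, C7 a ketone bearing the C(CH3)2OH group; drawn as the 3-enol, present as its potassium enolate) | OC1=C(-c3cc(C)c4cc(C(C)C)ccc(C)c3-4)C(C)=C(C=O)C1=C(C)C(-c3cc(C)c4cc(C(C)C)ccc(C)c3-4)=CC(=O)C(C)(C)O | intermediate
10 | 4-hydroxy-4-(2-hydroxypropan-2-yl)-3,7-dimethyl-1-oxo-2,6-di(Gu)-1,4-dihydro-3aH-indene-3a-carbaldehyde (indenone numbering; diastereomer mixture) | O=C1C(-c3cc(C)c4cc(C(C)C)ccc(C)c3-4)=C(C)C2(C=O)C(O)(C(C)(C)O)C=C(-c3cc(C)c4cc(C(C)C)ccc(C)c3-4)C(C)=C12 | intermediate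
11 | 4-(2-hydroxypropan-2-yl)-3,7-dimethyl-2,6-bis[3,8-dimethyl-5-(propan-2-yl)azulen-1-yl]-1H-inden-1-one (achiral) | CC1=C(c2cc(C)c3cc(C(C)C)ccc(C)c2-3)C(=O)c2c(C)c(-c3cc(C)c4cc(C(C)C)ccc(C)c3-4)cc(C(C)(C)O)c21 | target

**Totals**
Total step count: 3. Longest linear sequence: 3 steps (1 → 2 → 5 → 11); guaiazulene enters a second and third time in step 2.

**Steps most likely to fail, with fallbacks**

Step 3 is the most likely to fail. The site of O2 attack, closure of the peroxide onto C6 instead of C8, attack at C3a with loss of C4, and dehydration of 7 to the isopropenyl compound are not under reagent control. The fallback replaces the aerobic cascade by a stepwise quinol formation, nucleophilic epoxidation and semipinacol shift. It sets out from carbinol azulenol 7, which is made from 5 by the Ag2O/AcOH part of step 3 and is worked up under Ar instead of being exposed to base and O2. PhI(OAc)2 in aqueous MeCN at −20 °C dearomatises the hub with water capture at C7 and gives 2,5-di(Gu)-7-hydroxy-7-(2-hydroxypropan-2-yl)-1,4-dimethylazulen-3(7H)-one F1, a p-quinol-type dienone. H2O2/NaOH then adds at the dienone δ-carbon C8 and closes on C8a (Weitz–Scheffer epoxidation of the γ,δ-double bond; the other δ-carbon, C6, is deactivated and shielded by the donor azulenyl group on C5) to give 2,5-di(Gu)-8,8a-epoxy-7-hydroxy-7-(2-hydroxypropan-2-yl)-1,4-dimethyl-8,8a-dihydroazulen-3(7H)-one F2. BF3·OEt2 at −78 °C opens the epoxide at the tertiary, doubly allylic carbon C8a (pentadienyl-type cation over C8a, C4 and C6), and C7 migrates from C8 to C8a (the epoxide → ring-contracted aldehyde rearrangement). This delivers formyl carbinol 10, where the route is rejoined; K2CO3 in aqueous THF, now without O2, completes the deformylative aromatisation to 11.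

Step 2 is the second most likely to fail. Over-oxidation of 5 to the quinone methide, air oxidation of 5 during isolation, homocoupling of the azulenol, oxidation of guaiazulene itself to its 3,3'-dimer, or ipso attack at C7 can all compete. The fallback fixes both positions by halogenation, forms the two bonds by palladium catalysis and carries the oxygen as an acetate until the end. It sets out from 2. NaOMe frees azulenol 3, and NBS (2.0 equiv, THF, −78 °C) brominates its two ortho/para-type C–H sites to give 2,5-dibromo-7-isopropyl-1,4-dimethylazulen-3-ol F3. Acetylation in the same flask (Ac2O, pyridine) gives 2,5-dibromo-7-isopropyl-1,4-dimethylazulen-3-yl acetate F4, which is isolated. Twofold direct C–H arylation of guaiazulene 1 at C3 with F4 (Pd(OAc)2, XPhos, PivOH, K2CO3, toluene, 100 °C) gives the air-stable 2,5-di(Gu)-7-isopropyl-1,4-dimethylazulen-3-yl acetate F5. Methanolysis of F5 (K2CO3, degassed MeOH/THF, 0 °C, Ar) gives 5, where the route is rejoined.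

Step 1 is the third. Radical benzoyloxylation of the C1 methyl group or 3,3'-dimerisation may compete with clean C3 substitution. The fallback reverses the polarity at C3. It sets out from 1. NBS (THF, −78 °C) gives 3-bromo-7-isopropyl-1,4-dimethylazulene F6, which is kept cold and not isolated. t-BuLi (2 equiv, −78 °C) gives (7-isopropyl-1,4-dimethylazulen-3-yl)lithium F7. Inverse addition of F7 to (BzO)2 at −78 °C (aryllithium attack on the peroxide oxygen) gives 2, where the route is rejoined.

**Further compounds**
F1 | step 3 | 2,5-di(Gu)-7-hydroxy-7-(2-hydroxypropan-2-yl)-1,4-dimethylazulen-3(7H)-one (racemic) | O=C1C(-c3cc(C)c4cc(C(C)C)ccc(C)c3-4)=C(C)C2=CC(O)(C(C)(C)O)C=C(-c3cc(C)c4cc(C(C)C)ccc(C)c3-4)C(C)=C12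
F2 | step 3 | 2,5-di(Gu)-8,8a-epoxy-7-hydroxy-7-(2-hydroxypropan-2-yl)-1,4-dimethyl-8,8a-dihydroazulen-3(7H)-one (diastereomer mixture) | O=C1C(-c5cc(C)c6cc(C(C)C)ccc(C)c5-6)=C(C)C23OC2C(O)(C(C)(C)O)C=C(-c5cc(C)c6cc(C(C)C)ccc(C)c5-6)C(C)=C13
F3 | step 2 | 2,5-dibromo-7-isopropyl-1,4-dimethylazulen-3-ol | Oc1c(Br)c(C)c2cc(C(C)C)cc(Br)c(C)c1-2
F4 | step 2 | 2,5-dibromo-7-isopropyl-1,4-dimethylazulen-3-yl acetate | CC(=O)Oc1c(Br)c(C)c2cc(C(C)C)cc(Br)c(C)c1-2
F5 | step 2 | 2,5-di(Gu)-7-isopropyl-1,4-dimethylazulen-3-yl acetate | CC(=O)Oc1c(-c3cc(C)c4cc(C(C)C)ccc(C)c3-4)c(C)c2cc(C(C)C)cc(-c3cc(C)c4cc(C(C)C)ccc(C)c3-4)c(C)c1-2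
F6 | step 1 | 3-bromo-7-isopropyl-1,4-dimethylazulene | Brc1cc(C)c2cc(C(C)C)ccc(C)c1-2
F7 | step 1 | (7-isopropyl-1,4-dimethylazulen-3-yl)lithium | [Li]c1cc(C)c2cc(C(C)C)ccc(C)c1-2
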